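**Retrosynthetic overview**
1. Target ⇒ tartrate-controlled epoxidation of the C14 allylic alcohol of a macrocyclic 1(10),2-dienolide; the 1,10-epoxide is the last ring.
2. Macrocycle ⇒ intramolecular Ni/Cr vinylation–lactonization of an acyclic (Z)-β-bromo enoate / α,β-epoxy aldehyde: the C6–C7 bond, the 10-membered carbocycle and the butenolide form in one operation, and C6 is set by Felkin–Anh addition.
3. Seco-aldehyde ⇒ Sonogashira union at C1–C2 of a vinyl iodide (C7–C14 half) with an alkynyl epoxy alcohol (C2–C6 half), then Lindlar reduction (2Z).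
4. Left half ⇒ propargyl alcohol + allylmagnesium bromide (carbomagnesiation/iodination), ozonolysis, asymmetric propiolate addition (C8), anti bromo-hydroxymethylation of the ynoate (C7=C11, C13).
5. Right half ⇒ Sharpless epoxidation of commercial (Z)-3-methylpent-2-en-4-yn-1-ol. Ring order: 4,5-epoxide → carbocycle + butenolide together → 1,10-epoxide.

Assumption: germacrane numbering (C1–C15) is used for position labels (target = 1R,4R,5S,6S,8S,10S; C2/C9 trans on the 1,10-epoxide, C3/C6 cis on the 4,5-epoxide), and each named chiral ligand is the antipode that gives the facial sense stated in its step.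

**Step 1**
Reactants: 1 prop-2-yn-1-ol (propargyl alcohol); 2 allylmagnesium bromide
Product: 4 (Z)-2-(iodomethylene)pent-4-en-1-ol, via vinylmagnesium alkoxide 3 (not isolated)
Conditions: 2 (2.6 equiv), CuI (10 mol %), Et2O, 0 °C → rt; then I2, THF, −40 → 0 °C
Reagents that add atoms: iodine (II)
Why: Duboudin-type anti-carbomagnesiation of the propargylic alkoxide puts allyl on C10 and magnesium on C1 inside a five-membered chelate, so iodinolysis with retention gives the iodide cis to CH2OH, which fixes the later C2-cis-to-C14 geometry of the C1=C10 unit.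

**Step 2**
Reactants: 4 (Z)-2-(iodomethylene)pent-4-en-1-ol
Product: 5 (Z)-tert-butyl{[2-(iodomethylene)pent-4-en-1-yl]oxy}dimethylsilane
Conditions: TBSCl, imidazole, CH2Cl2, 0 °C → rt
Reagents that add atoms: tert-butyldimethylsilyl chloride (CC(C)(C)[Si](C)(C)Cl)
Why: Standard silylation of the primary allylic alcohol masks C14–OH through the acylation and oxidation steps.

**Step 3**
Reactants: 5 (Z)-tert-butyl{[2-(iodomethylene)pent-4-en-1-yl]oxy}dimethylsilane
Product: 7 (Z)-3-{[(tert-butyldimethylsilyl)oxy]methyl}-4-iodobut-3-enal, via ozonide 6 (not isolated)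
Conditions: O3, CH2Cl2, −78 °C (Sudan Red 7B end point); then PPh3, −78 °C → rt
Reagents that add atoms: ozone ([O-][O+]=O)
Why: Ozonolysis with reductive work-up cleaves the electron-rich terminal alkene much faster than the iodine-deactivated trisubstituted alkene, giving the C8 aldehyde, which is used at once because it is β,γ-unsaturated.

**Step 4**
Reactants: 7 (Z)-3-{[(tert-butyldimethylsilyl)oxy]methyl}-4-iodobut-3-enal; 8 methyl propiolate
Product: 9 methyl (4S,6Z)-6-{[(tert-butyldimethylsilyl)oxy]methyl}-4-hydroxy-7-iodohept-6-en-2-ynoate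
Conditions: Me2Zn, (R,R)-ProPhenol (20 mol %), Ph3P=O (40 mol %), toluene, 0 °C
Reagents that add atoms: none
Why: Zn–ProPhenol catalysed asymmetric alkynylation adds the zinc propiolate to the Re face of the aldehyde under mild conditions that tolerate the enolizable aldehyde, setting C8 as S.

**Step 5**
Reactants: 9 methyl (4S,6Z)-6-{[(tert-butyldimethylsilyl)oxy]methyl}-4-hydroxy-7-iodohept-6-en-2-ynoate
Product: 10 methyl (4S,6Z)-6-{[(tert-butyldimethylsilyl)oxy]methyl}-7-iodo-4-(methacryloyloxy)hept-6-en-2-ynoate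
Conditions: methacryloyl chloride, Et3N, DMAP (cat.), CH2Cl2, −20 → 0 °C
Reagents that add atoms: methacryloyl chloride (C=C(C)C(Cl)=O)
Why: Acylation of the secondary propargylic alcohol installs the final C8 ester early, with no change at the stereocentre.

**Step 6**
Reactants: 10 methyl (4S,6Z)-6-{[(tert-butyldimethylsilyl)oxy]methyl}-7-iodo-4-(methacryloyloxy)hept-6-en-2-ynoate
Product: 12 methyl (2Z,4S,6Z)-2-(acetoxymethyl)-3-bromo-6-{[(tert-butyldimethylsilyl)oxy]methyl}-7-iodo-4-(methacryloyloxy)hepta-2,6-dienoate, via bromomagnesium alkoxide 11 (not isolated)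
Conditions: MgBr2·OEt2, CH2O (THF solution from cracked paraformaldehyde), CH2Cl2, −20 → 0 °C; then Ac2O, DMAP (cat.), 0 °C
Reagents that add atoms: magnesium bromide ([Mg+2].[Br-].[Br-]); formaldehyde (C=O); acetic anhydride (CC(=O)OC(C)=O)
Why: Proposed new method: Mg-activated conjugate addition of bromide to the ynoate gives a β-bromo allenoate that is trapped at C11 by formaldehyde on the side away from the halide (net anti addition, Br cis to CO2Me and CH2O cis to C8), and the alkoxide is acetylated in the same flask; the closest known reaction type is the Z-selective halo-aldol (β-halo Morita–Baylis–Hillman) reaction of propiolates with MgI2 or TiCl4/halide, and the same anti sense is seen in HX additions to 2-alkynoates.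

**Step 7**
Reactants: 13 (Z)-3-methylpent-2-en-4-yn-1-ol
Product: 14 [(2S,3R)-3-ethynyl-3-methyloxiran-2-yl]methanol
Conditions: Ti(OiPr)4 (10 mol %), L-(+)-DET (12 mol %), t-BuOOH, 4 Å MS, CH2Cl2, −20 °C
Reagents that add atoms: tert-butyl hydroperoxide (CC(C)(C)OO)
Why: Katsuki–Sharpless asymmetric epoxidation of this nerol-type (Z)-allylic alcohol with L-(+)-tartrate gives the (2S,3R) epoxide, setting C4 (R) and C5 (S) and the cis epoxide geometry from the Z alkene.

**Step 8**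
Reactants: 12 methyl (2Z,4S,6Z)-2-(acetoxymethyl)-3-bromo-6-{[(tert-butyldimethylsilyl)oxy]methyl}-7-iodo-4-(methacryloyloxy)hepta-2,6-dienoate; 14 [(2S,3R)-3-ethynyl-3-methyloxiran-2-yl]methanol
Product: 15 methyl (2Z,4S,6Z)-2-(acetoxymethyl)-3-bromo-6-{[(tert-butyldimethylsilyl)oxy]methyl}-9-[(2R,3S)-3-(hydroxymethyl)-2-methyloxiran-2-yl]-4-(methacryloyloxy)nona-2,6-dien-8-ynoate
Conditions: PdCl2(PPh3)2 (3 mol %), CuI (6 mol %), Et3N, THF, 0 °C → rt
Reagents that add atoms: none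
Why: Sonogashira coupling takes place at the unhindered C(sp2)–I bond in preference to the tetrasubstituted C–Br bond and keeps the alkene geometry, joining C1 to C2.

**Step 9**
Reactants: 15 methyl (2Z,4S,6Z)-2-(acetoxymethyl)-3-bromo-6-{[(tert-butyldimethylsilyl)oxy]methyl}-9-[(2R,3S)-3-(hydroxymethyl)-2-methyloxiran-2-yl]-4-(methacryloyloxy)nona-2,6-dien-8-ynoate
Product: 16 methyl (2Z,4S,6Z,8Z)-2-(acetoxymethyl)-3-bromo-6-{[(tert-butyldimethylsilyl)oxy]methyl}-9-[(2R,3S)-3-(hydroxymethyl)-2-methyloxiran-2-yl]-4-(methacryloyloxy)nona-2,6,8-trienoate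
Conditions: H2 (1 atm), Lindlar catalyst, quinoline, EtOAc, rt (stopped at 1 equiv H2)
Reagents that add atoms: none
Why: Lindlar syn-semihydrogenation of the only alkyne gives the 2Z alkene, with quinoline poisoning to spare the alkenes, the vinyl bromide and the epoxide.

**Step 10**
Reactants: 16 methyl (2Z,4S,6Z,8Z)-2-(acetoxymethyl)-3-bromo-6-{[(tert-butyldimethylsilyl)oxy]methyl}-9-[(2R,3S)-3-(hydroxymethyl)-2-methyloxiran-2-yl]-4-(methacryloyloxy)nona-2,6,8-trienoate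
Product: 17 methyl (2Z,4S,6Z,8Z)-2-(acetoxymethyl)-3-bromo-6-{[(tert-butyldimethylsilyl)oxy]methyl}-9-[(2R,3R)-3-formyl-2-methyloxiran-2-yl]-4-(methacryloyloxy)nona-2,6,8-trienoate
Conditions: Dess–Martin periodinane, pyridine, CH2Cl2, 0 °C
Reagents that add atoms: none
Why: Buffered Dess–Martin oxidation of the only free alcohol gives the α,β-epoxy aldehyde without epimerization or epoxide opening (the descriptor at C5 changes only through CIP priorities).

**Step 11**
Reactants: 17 methyl (2Z,4S,6Z,8Z)-2-(acetoxymethyl)-3-bromo-6-{[(tert-butyldimethylsilyl)oxy]methyl}-9-[(2R,3R)-3-formyl-2-methyloxiran-2-yl]-4-(methacryloyloxy)nona-2,6,8-trienoate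
Product: 20 (4R,5S,6S,8S)-13-acetoxy-14-[(tert-butyldimethylsilyl)oxy]-4,5-epoxy-8-(methacryloyloxy)germacra-1(10),2Z,7(11)-trien-12,6-olide (C2 trans to C9 across C1=C10), via vinylchromium species 18 (not isolated), via seco hydroxy ester 19 (not isolated)
Conditions: CrCl2 (10 equiv), NiCl2 (20 mol %), DMSO–THF, 2 mM (slow addition), rt
Reagents that add atoms: none
Why: In this intramolecular Nozaki–Hiyama–Kishi reaction Ni inserts into the activated C7–Br bond, the vinylchromium adds to the epoxy aldehyde anti to the epoxide C–O bond (Felkin–Anh, erythro, 6S), and the C6 alkoxide, held cis to CO2Me, lactonizes at once, so the 10-membered carbocycle and the butenolide form together.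

**Step 12**
Reactants: 20 (4R,5S,6S,8S)-13-acetoxy-14-[(tert-butyldimethylsilyl)oxy]-4,5-epoxy-8-(methacryloyloxy)germacra-1(10),2Z,7(11)-trien-12,6-olide
Product: 21 (4R,5S,6S,8S)-13-acetoxy-4,5-epoxy-14-hydroxy-8-(methacryloyloxy)germacra-1(10),2Z,7(11)-trien-12,6-olide
Conditions: HF·pyridine, pyridine, THF, 0 °C
Reagents that add atoms: none
Why: Buffered fluoride cleaves the primary allylic silyl ether without touching the esters, the lactone or the vinyl epoxide.

**Step 13**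
Reactants: 21 (4R,5S,6S,8S)-13-acetoxy-4,5-epoxy-14-hydroxy-8-(methacryloyloxy)germacra-1(10),2Z,7(11)-trien-12,6-olide
Product: 22 CNP0207684.1, (1R,4R,5S,6S,8S,10S)-13-acetoxy-1,10:4,5-diepoxy-14-hydroxy-8-(methacryloyloxy)germacra-2Z,7(11)-dien-12,6-olide
Conditions: Ti(OiPr)4 (20 mol %), L-(+)-DIPT (24 mol %), t-BuOOH, 4 Å MS, CH2Cl2, −20 °C
Reagents that add atoms: tert-butyl hydroperoxide (CC(C)(C)OO)
Why: Sharpless asymmetric epoxidation is directed by C14–OH to the C1=C10 alkene only, and L-(+)-tartrate delivers oxygen to the face that gives 1R,10S, while the alkene geometry gives the trans epoxide.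

**Compound list**
1 | prop-2-yn-1-ol (propargyl alcohol) | C#CCO | starting material
2 | allylmagnesium bromide | C=CC[Mg]Br | starting material
3 | bromomagnesium (Z)-2-[(bromomagnesio)methylene]pent-4-en-1-olate | C=CC/C(CO[Mg]Br)=C/[Mg]Br | intermediate
4 | (Z)-2-(iodomethylene)pent-4-en-1-ol | C=CC/C(CO)=C/I | intermediate
5 | (Z)-tert-butyl{[2-(iodomethylene)pent-4-en-1-yl]oxy}dimethylsilane | C=CC/C(CO[Si](C)(C)C(C)(C)C)=C/I | intermediate
6 | 3-[(Z)-2-{[(tert-butyldimethylsilyl)oxy]methyl}-3-iodoprop-2-en-1-yl]-1,2,4-trioxolane (ozonide) | CC(C)(C)[Si](C)(C)OC/C(CC1OCOO1)=C\I | intermediate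
7 | (Z)-3-{[(tert-butyldimethylsilyl)oxy]methyl}-4-iodobut-3-enal | CC(C)(C)[Si](C)(C)OC/C(CC=O)=C\I | intermediate
8 | methyl propiolate | C#CC(=O)OC | starting material
9 | methyl (4S,6Z)-6-{[(tert-butyldimethylsilyl)oxy]methyl}-4-hydroxy-7-iodohept-6-en-2-ynoate | COC(=O)C#C[C@@H](O)C/C(CO[Si](C)(C)C(C)(C)C)=C/I | intermediate
10 | methyl (4S,6Z)-6-{[(tert-butyldimethylsilyl)oxy]methyl}-7-iodo-4-(methacryloyloxy)hept-6-en-2-ynoate | COC(=O)C#C[C@@H](OC(=O)C(C)=C)C/C(CO[Si](C)(C)C(C)(C)C)=C/I | intermediate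
11 | methyl (2Z,4S,6Z)-3-bromo-6-{[(tert-butyldimethylsilyl)oxy]methyl}-2-(hydroxymethyl)-7-iodo-4-(methacryloyloxy)hepta-2,6-dienoate (present as its bromomagnesium alkoxide) | COC(=O)/C(CO)=C(\Br)[C@@H](OC(=O)C(C)=C)C/C(CO[Si](C)(C)C(C)(C)C)=C/I | intermediate
12 | methyl (2Z,4S,6Z)-2-(acetoxymethyl)-3-bromo-6-{[(tert-butyldimethylsilyl)oxy]methyl}-7-iodo-4-(methacryloyloxy)hepta-2,6-dienoate | COC(=O)/C(COC(C)=O)=C(\Br)[C@@H](OC(=O)C(C)=C)C/C(CO[Si](C)(C)C(C)(C)C)=C/I | intermediate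
13 | (Z)-3-methylpent-2-en-4-yn-1-ol | C#C/C(C)=C\CO | starting material
14 | [(2S,3R)-3-ethynyl-3-methyloxiran-2-yl]methanol | C#C[C@@]1(C)O[C@H]1CO | intermediate
15 | methyl (2Z,4S,6Z)-2-(acetoxymethyl)-3-bromo-6-{[(tert-butyldimethylsilyl)oxy]methyl}-9-[(2R,3S)-3-(hydroxymethyl)-2-methyloxiran-2-yl]-4-(methacryloyloxy)nona-2,6-dien-8-ynoate | COC(=O)/C(COC(C)=O)=C(\Br)[C@@H](OC(=O)C(C)=C)C/C(CO[Si](C)(C)C(C)(C)C)=C/C#C[C@@]1(C)O[C@H]1CO | intermediate
16 | methyl (2Z,4S,6Z,8Z)-2-(acetoxymethyl)-3-bromo-6-{[(tert-butyldimethylsilyl)oxy]methyl}-9-[(2R,3S)-3-(hydroxymethyl)-2-methyloxiran-2-yl]-4-(methacryloyloxy)nona-2,6,8-trienoate | COC(=O)/C(COC(C)=O)=C(\Br)[C@@H](OC(=O)C(C)=C)C/C(CO[Si](C)(C)C(C)(C)C)=C/C=C\[C@@]1(C)O[C@H]1CO | intermediate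
17 | methyl (2Z,4S,6Z,8Z)-2-(acetoxymethyl)-3-bromo-6-{[(tert-butyldimethylsilyl)oxy]methyl}-9-[(2R,3R)-3-formyl-2-methyloxiran-2-yl]-4-(methacryloyloxy)nona-2,6,8-trienoate | COC(=O)/C(COC(C)=O)=C(\Br)[C@@H](OC(=O)C(C)=C)C/C(CO[Si](C)(C)C(C)(C)C)=C/C=C\[C@@]1(C)O[C@H]1C=O | intermediate
18 | C7 dichlorochromium(III) alkenyl species derived from 17 (Cr in place of Br, geometry retained) | COC(=O)/C(COC(C)=O)=C(\[Cr](Cl)Cl)[C@@H](OC(=O)C(C)=C)C/C(CO[Si](C)(C)C(C)(C)C)=C/C=C\[C@@]1(C)O[C@H]1C=O | intermediate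
19 | methyl (4R,5S,6S,8S)-13-acetoxy-14-[(tert-butyldimethylsilyl)oxy]-4,5-epoxy-6-hydroxy-8-(methacryloyloxy)germacra-1(10),2Z,7(11)-trien-12-oate, C6–O cis to CO2Me (present as its Cr(III) alkoxide) | C=C(C)C(=O)O[C@H]1C/C(CO[Si](C)(C)C(C)(C)C)=C/C=C\[C@@]2(C)O[C@H]2[C@@H](O)/C1=C(/COC(C)=O)C(=O)OC | intermediate
20 | (4R,5S,6S,8S)-13-acetoxy-14-[(tert-butyldimethylsilyl)oxy]-4,5-epoxy-8-(methacryloyloxy)germacra-1(10),2Z,7(11)-trien-12,6-olide (C2 trans to C9 across C1=C10) | C=C(C)C(=O)O[C@H]1C/C(CO[Si](C)(C)C(C)(C)C)=C/C=C\[C@@]2(C)O[C@H]2[C@H]2OC(=O)C(COC(C)=O)=C12 | intermediate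
21 | (4R,5S,6S,8S)-13-acetoxy-4,5-epoxy-14-hydroxy-8-(methacryloyloxy)germacra-1(10),2Z,7(11)-trien-12,6-olide | C=C(C)C(=O)O[C@H]1C/C(CO)=C/C=C\[C@@]2(C)O[C@H]2[C@H]2OC(=O)C(COC(C)=O)=C12 | intermediate
22 | CNP0207684.1, (1R,4R,5S,6S,8S,10S)-13-acetoxy-1,10:4,5-diepoxy-14-hydroxy-8-(methacryloyloxy)germacra-2Z,7(11)-dien-12,6-olide | C=C(C)C(=O)O[C@H]1C[C@@]2(CO)O[C@@H]2/C=C\[C@@]2(C)O[C@H]2[C@H]2OC(=O)C(COC(C)=O)=C12 | target

**Totals**
Total step count: 13. Longest linear sequence: 12 (steps 1–6, then 8–13; step 7 is the one-step side branch).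

**Three steps most likely to fail**

Step 6 (bromo-hydroxymethylation; regio- and stereochemistry of a tetrasubstituted alkene on a γ-acyloxy ynoate). The fallback sets out from 9 and comes back at 12; it fixes the geometry with a temporary tether instead of relying on the face of an allenoate. Alcohol 9 is silylated with (bromomethyl)chlorodimethylsilane and imidazole to methyl (4S,6Z)-4-{[(bromomethyl)dimethylsilyl]oxy}-6-{[(tert-butyldimethylsilyl)oxy]methyl}-7-iodohept-6-en-2-ynoate F1. Catalytic Bu4NBr with MgBr2·OEt2 then adds bromide to C7, and the allenoate alkylates at C11 through the tether, closing the six-membered methyl (6S)-5-bromo-6-[(2Z)-2-{[(tert-butyldimethylsilyl)oxy]methyl}-3-iodoprop-2-en-1-yl]-2,2-dimethyl-3,6-dihydro-2H-1,2-oxasiline-4-carboxylate F2; the ring forces C13 cis to C8 and Br cis to CO2Me. Tamao oxidation (KF, KHCO3, H2O2) gives methyl (2Z,4S,6Z)-3-bromo-6-{[(tert-butyldimethylsilyl)oxy]methyl}-4-hydroxy-2-(hydroxymethyl)-7-iodohepta-2,6-dienoate F3. Selective acetylation of the primary alcohol (Ac2O, 2,4,6-collidine, −40 °C) gives methyl (2Z,4S,6Z)-2-(acetoxymethyl)-3-bromo-6-{[(tert-butyldimethylsilyl)oxy]methyl}-4-hydroxy-7-iodohepta-2,6-dienoate F4, and methacryloyl chloride/Et3N/DMAP returns to 12.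

Step 11 (macrocyclization; strain of the E,Z-diene in the ring, Cr/Ni sensitivity of the epoxy aldehyde and vinyl epoxide). The fallback sets out from 16 and comes back at 22; it cyclizes a seco-compound that already carries both epoxides, so C1 and C10 are sp3 in the ring-closing step. HF·pyridine removes the silyl group from 16 to give the C6,C14-diol, methyl (2Z,4S,6Z,8Z)-2-(acetoxymethyl)-3-bromo-6-(hydroxymethyl)-9-[(2R,3S)-3-(hydroxymethyl)-2-methyloxiran-2-yl]-4-(methacryloyloxy)nona-2,6,8-trienoate F5. Sharpless epoxidation (L-(+)-DIPT) of its only allylic alcohol gives the bis-epoxide diol, methyl (2Z,4S)-2-(acetoxymethyl)-3-bromo-5-[(2S,3R)-2-(hydroxymethyl)-3-{(Z)-2-[(2R,3S)-3-(hydroxymethyl)-2-methyloxiran-2-yl]ethenyl}oxiran-2-yl]-4-(methacryloyloxy)pent-2-enoate F6. TEMPO/PhI(OAc)2 oxidizes the less hindered C6 alcohol (the C14 alcohol is neopentyl-like) to the corresponding C6 aldehyde, methyl (2Z,4S)-2-(acetoxymethyl)-3-bromo-5-[(2S,3R)-3-{(Z)-2-[(2R,3R)-3-formyl-2-methyloxiran-2-yl]ethenyl}-2-(hydroxymethyl)oxiran-2-yl]-4-(methacryloyloxy)pent-2-enoate F7. The same CrCl2/NiCl2 cyclization–lactonization on F7 gives 22 directly.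

Step 13 (face selectivity of the tartrate catalyst on a constrained macrocyclic dienol; Ti-sensitivity of the vinyl epoxide product). The fallback sets out from 20 and comes back at 22; it uses conformational control of the macrocycle instead of hydroxyl-directed reagent control. Silyl ether 20 is epoxidized with dimethyldioxirane (acetone, −20 °C) at its most electron-rich trisubstituted C1=C10 alkene from the peripheral face to give the 14-O-tert-butyldimethylsilyl ether of 22, (1R,4R,5S,6S,8S,10S)-13-acetoxy-14-[(tert-butyldimethylsilyl)oxy]-1,10:4,5-diepoxy-8-(methacryloyloxy)germacra-2Z,7(11)-dien-12,6-olide F8. HF·pyridine then gives 22.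

**Further compounds**
F1 | step 6 | methyl (4S,6Z)-4-{[(bromomethyl)dimethylsilyl]oxy}-6-{[(tert-butyldimethylsilyl)oxy]methyl}-7-iodohept-6-en-2-ynoate | COC(=O)C#C[C@@H](O[Si](C)(C)CBr)C/C(CO[Si](C)(C)C(C)(C)C)=C/I
F2 | step 6 | methyl (6S)-5-bromo-6-[(2Z)-2-{[(tert-butyldimethylsilyl)oxy]methyl}-3-iodoprop-2-en-1-yl]-2,2-dimethyl-3,6-dihydro-2H-1,2-oxasiline-4-carboxylate | COC(=O)C1=C(Br)[C@H](C/C(CO[Si](C)(C)C(C)(C)C)=C/I)O[Si](C)(C)C1
F3 | step 6 | methyl (2Z,4S,6Z)-3-bromo-6-{[(tert-butyldimethylsilyl)oxy]methyl}-4-hydroxy-2-(hydroxymethyl)-7-iodohepta-2,6-dienoate | COC(=O)/C(CO)=C(\Br)[C@@H](O)C/C(CO[Si](C)(C)C(C)(C)C)=C/I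
F4 | step 6 | methyl (2Z,4S,6Z)-2-(acetoxymethyl)-3-bromo-6-{[(tert-butyldimethylsilyl)oxy]methyl}-4-hydroxy-7-iodohepta-2,6-dienoate | COC(=O)/C(COC(C)=O)=C(\Br)[C@@H](O)C/C(CO[Si](C)(C)C(C)(C)C)=C/I
F5 | step 11 | methyl (2Z,4S,6Z,8Z)-2-(acetoxymethyl)-3-bromo-6-(hydroxymethyl)-9-[(2R,3S)-3-(hydroxymethyl)-2-methyloxiran-2-yl]-4-(methacryloyloxy)nona-2,6,8-trienoate | COC(=O)/C(COC(C)=O)=C(\Br)[C@@H](OC(=O)C(C)=C)C/C(CO)=C/C=C\[C@@]1(C)O[C@H]1CO
F6 | step 11 | methyl (2Z,4S)-2-(acetoxymethyl)-3-bromo-5-[(2S,3R)-2-(hydroxymethyl)-3-{(Z)-2-[(2R,3S)-3-(hydroxymethyl)-2-methyloxiran-2-yl]ethenyl}oxiran-2-yl]-4-(methacryloyloxy)pent-2-enoate | COC(=O)/C(COC(C)=O)=C(\Br)[C@@H](OC(=O)C(C)=C)C[C@@]1(CO)O[C@@H]1/C=C\[C@@]1(C)O[C@H]1CO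
F7 | step 11 | methyl (2Z,4S)-2-(acetoxymethyl)-3-bromo-5-[(2S,3R)-3-{(Z)-2-[(2R,3R)-3-formyl-2-methyloxiran-2-yl]ethenyl}-2-(hydroxymethyl)oxiran-2-yl]-4-(methacryloyloxy)pent-2-enoate | COC(=O)/C(COC(C)=O)=C(\Br)[C@@H](OC(=O)C(C)=C)C[C@@]1(CO)O[C@@H]1/C=C\[C@@]1(C)O[C@H]1C=O
F8 | step 13 | (1R,4R,5S,6S,8S,10S)-13-acetoxy-14-[(tert-butyldimethylsilyl)oxy]-1,10:4,5-diepoxy-8-(methacryloyloxy)germacra-2Z,7(11)-dien-12,6-olide | C=C(C)C(=O)O[C@H]1C[C@@]2(CO[Si](C)(C)C(C)(C)C)O[C@@H]2/C=C\[C@@]2(C)O[C@H]2[C@H]2OC(=O)C(COC(C)=O)=C12
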